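**Retrosynthetic overview**

1. The target is an ester of two bicyclic 2-benzoxepin-1-one halves: cut the C4-carbonyl–O–CH2(C9) ester into a carboxylic acid half and a primary alcohol half (Yamaguchi esterification, then acid removal of one TBS ether and one tert-butyl ester).
2. Each half comes from an acyclic keto-enoate alkenylboronate in one rhodium-catalysed cascade: the C5–C5a bond forms first (seven-membered lactone, 1,4-addition), the C9–C9a bond second (cyclohexane, aldol); three stereocentres are set per half.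
3. Enabling feature: C5a is the β-carbon and C9a the α-carbon of the lactone carbonyl C1, C9 is a tertiary carbinol β to C1 (an aldol motif inside the cyclohexane), and on C4=C5 the vinylic C5 is cis to the C3H2–O arm. An alkenyl metal at C5, tethered through the C1 ester, can therefore add to C5a and hand its enolate, locked E inside the new lactone, to the C9 ketone.
4. The acyclic precursor comes from a Horner–Wadsworth–Emmons union of a 2-isopropyl-5-oxo aldehyde (organocatalytic Michael addition of isovaleraldehyde to a silyloxy vinyl ketone; sets C6) with a boryl phosphonate made from tert-butyl 2-(bromomethyl)acrylate.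

Key step: step 9

Remark: read as drawn, the half with the free CH2OH is (5aS,6R,9S,9aS) and the half with the CO2H is (5aR,6S,9R,9aR); the two bicycles are mirror images, so both enantiomers of the monomer are made with the two antipodes of the same catalysts.
Remark: ring locants are those of the 2-benzoxepin-1-one bicycle (C1 lactone C=O, O2, C3H2, C4, C5, C5a, C6 (i-Pr), C7, C8, C9 (C(OH)CH2O), C9a); rhodium-bound intermediates are drawn without the phosphine.

**Route**

Step 1
Reactants: 1 2-[(tert-butyldimethylsilyl)oxy]acetaldehyde; 2 vinylmagnesium bromide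
Product: 4 (±)-1-[(tert-butyldimethylsilyl)oxy]but-3-en-2-ol, via bromomagnesium alkoxide 3 (not isolated)
Conditions: THF, −78 → 0 °C; then H2O
Reagents that add atoms: none
Why: 1,2-addition of the vinyl Grignard reagent to the aldehyde; the new carbinol centre is racemic and is erased in step 2.

Step 2
Reactants: 4 (±)-1-[(tert-butyldimethylsilyl)oxy]but-3-en-2-ol
Product: 5 1-[(tert-butyldimethylsilyl)oxy]but-3-en-2-one
Conditions: Dess–Martin periodinane, CH2Cl2, 0 °C → rt; used without storage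
Reagents that add atoms: none
Why: Dess–Martin oxidation of the secondary allylic alcohol under neutral conditions that should leave the silyl ether and the polymerization-prone enone intact.

Step 3
Reactants: 5 1-[(tert-butyldimethylsilyl)oxy]but-3-en-2-one; 6 3-methylbutanal
Product: 7 (2R)-6-[(tert-butyldimethylsilyl)oxy]-5-oxo-2-(propan-2-yl)hexanal
Conditions: (R)-2-(methoxydiphenylmethyl)pyrrolidine (5 mol %), ethyl 3,4-dihydroxybenzoate (20 mol %), neat, 4 °C
Reagents that add atoms: none
Why: enamine-catalysed Michael addition in which the (E)-enamine of 6 is shielded on one face by the diphenylmethoxymethyl group and adds to the enone terminus from the other, setting the isopropyl-bearing centre (future C6) as R.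

Step 4
Reactants: 8 tert-butyl 2-(bromomethyl)prop-2-enoate
Product: 9 tert-butyl 2,3-dibromo-2-(bromomethyl)propanoate
Conditions: Br2 (1.05 equiv), CH2Cl2, 0 °C → rt
Reagents that add atoms: bromine, BrBr
Why: electrophilic addition of bromine to the acrylate C=C; the product has no stereocentre because C2 carries two CH2Br groups.

Step 5
Reactants: 9 tert-butyl 2,3-dibromo-2-(bromomethyl)propanoate
Product: 10 tert-butyl (2Z)-3-bromo-2-(bromomethyl)prop-2-enoate
Conditions: DBU (1.05 equiv), Et2O, 0 °C; then LiBr (10 mol %), acetone, rt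
Reagents that add atoms: none
Why: E2 loss of HBr gives the β-bromoacrylate, and bromide-mediated SN2′ transposition should equilibrate the geometric isomers to the one with the vinylic bromine trans to the ester and cis to CH2Br, as in allylic bromides derived from Morita–Baylis–Hillman adducts (geometry to be confirmed by NOE).

Step 6
Reactants: 10 tert-butyl (2Z)-3-bromo-2-(bromomethyl)prop-2-enoate; 11 2-(diethoxyphosphoryl)acetic acid
Product: 13 tert-butyl (2E)-3-bromo-2-({[2-(diethoxyphosphoryl)acetyl]oxy}methyl)prop-2-enoate, via potassium phosphonoacetate 12 (not isolated)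
Conditions: KHCO3, DMF, 0 °C → rt
Reagents that add atoms: none
Why: SN2 O-alkylation of the carboxylate by the allylic bromide with a base too weak to deprotonate the phosphonate CH2; the alkene geometry is carried over (now named E).

Step 7
Reactants: 13 tert-butyl (2E)-3-bromo-2-({[2-(diethoxyphosphoryl)acetyl]oxy}methyl)prop-2-enoate
Product: 14 tert-butyl (2E)-2-({[2-(diethoxyphosphoryl)acetyl]oxy}methyl)-3-(4,4,5,5-tetramethyl-1,3,2-dioxaborolan-2-yl)prop-2-enoate
Conditions: B2pin2 (1.1 equiv), PdCl2(dppf) (3 mol %), KOAc, 1,4-dioxane, 80 °C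
Reagents that add atoms: bis(pinacolato)diboron, CC1(C)OB(OC1(C)C)B1OC(C)(C)C(C)(C)O1
Why: Miyaura borylation, in which oxidative addition into the activated alkenyl C–Br bond should outrun ionization of the allylic ester and boron enters with retention, cis to the CH2O arm.

Step 8
Reactants: 7 (2R)-6-[(tert-butyldimethylsilyl)oxy]-5-oxo-2-(propan-2-yl)hexanal; 14 tert-butyl (2E)-2-({[2-(diethoxyphosphoryl)acetyl]oxy}methyl)-3-(4,4,5,5-tetramethyl-1,3,2-dioxaborolan-2-yl)prop-2-enoate
Product: 16 tert-butyl (2E)-2-[({(2E,4R)-8-[(tert-butyldimethylsilyl)oxy]-7-oxo-4-(propan-2-yl)oct-2-enoyl}oxy)methyl]-3-(4,4,5,5-tetramethyl-1,3,2-dioxaborolan-2-yl)prop-2-enoate, via lithiated phosphonate 15 (not isolated)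
Conditions: LiCl, i-Pr2NEt, MeCN, 0 °C → rt
Reagents that add atoms: none
Why: Horner–Wadsworth–Emmons olefination under Masamune–Roush conditions, selective for the aldehyde over the ketone and E-selective, mild enough to keep the α-stereocentre and the alkenylboronate.

Step 9
Reactants: 16 tert-butyl (2E)-2-[({(2E,4R)-8-[(tert-butyldimethylsilyl)oxy]-7-oxo-4-(propan-2-yl)oct-2-enoyl}oxy)methyl]-3-(4,4,5,5-tetramethyl-1,3,2-dioxaborolan-2-yl)prop-2-enoate
Product: 19 tert-butyl (5aS,6R,9S,9aS)-9-{[(tert-butyldimethylsilyl)oxy]methyl}-9-hydroxy-1-oxo-6-(propan-2-yl)-1,3,5a,6,7,8,9,9a-octahydro-2-benzoxepine-4-carboxylate, via alkenylrhodium species 17 (not isolated), via lactone rhodium enolate 18 (not isolated)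
Conditions: [Rh(OH)((S)-BINAP)]2 (2.5 mol %), Et3N (1 equiv), 1,4-dioxane/H2O (20:1), 0.01 M, 60 °C
Reagents that add atoms: none
Why: Proposed new method: transmetalation of the alkenyl–Bpin to Rh(I)–OH gives alkenylrhodium 17, whose Rh–C5 bond inserts the tethered (E)-enoate at C5a to give the seven-membered lactone as its rhodium enolate 18, which adds to the C9 ketone before water can protonate it, and hydrolysis of the rhodium alkoxide regenerates Rh–OH. The closest known chemistry is the Rh/BINAP tandem conjugate addition–aldol cyclization of boronic acids with enone–ketones and the intramolecular 1,4-addition of alkenylrhodium species to tethered enoates; new here are the ester tether, the seven-membered ring and an ester-derived enolate as the aldol donor. The lactone closes in a 7-endo-trig mode, possible only because boron is cis to the CH2O arm on C4=C5 (and no β-oxygen elimination is open to 17), and the cyclohexane closes in a 6-(enolexo)-exo-trig aldol. C5a is set by the (S)-BINAP–Rh fragment choosing the enoate face (reagent control over the neighbouring C6 centre, the (R)-ligand to be used instead if this pairing proves mismatched). C9a and C9 follow from a chair Zimmerman–Traxler transition state in which the enolate, held E(O) by the lactone ring, and the ketone oxygen are bridged by rhodium with the isopropyl group, C5 and C1 equatorial, which should place the new OH equatorial and trans to the lactone carbonyl and CH2OTBS axial. The step needs insertion to outrun protodeboronation, intermolecular addition and enolate protonation, which high dilution, little water, a non-enolizing base and the six-membered reach of the C9 ketone are meant to secure.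

Step 10
Reactants: 19 tert-butyl (5aS,6R,9S,9aS)-9-{[(tert-butyldimethylsilyl)oxy]methyl}-9-hydroxy-1-oxo-6-(propan-2-yl)-1,3,5a,6,7,8,9,9a-octahydro-2-benzoxepine-4-carboxylate
Product: 20 (5aS,6R,9S,9aS)-9-{[(tert-butyldimethylsilyl)oxy]methyl}-9-hydroxy-1-oxo-6-(propan-2-yl)-1,3,5a,6,7,8,9,9a-octahydro-2-benzoxepine-4-carboxylic acid
Conditions: 85 % aq H3PO4 (5 equiv), toluene, rt
Reagents that add atoms: none
Why: acidolysis of the tert-butyl ester with loss of isobutene under conditions that the primary TBS ether, the lactone and the tertiary alcohol are expected to survive.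

Step 11
Reactants: 5 1-[(tert-butyldimethylsilyl)oxy]but-3-en-2-one; 6 3-methylbutanal
Product: 21 (2S)-6-[(tert-butyldimethylsilyl)oxy]-5-oxo-2-(propan-2-yl)hexanal
Conditions: (S)-2-(methoxydiphenylmethyl)pyrrolidine (5 mol %), ethyl 3,4-dihydroxybenzoate (20 mol %), neat, 4 °C
Reagents that add atoms: none
Why: the same enamine-catalysed Michael addition as step 3 with the antipodal catalyst, which should give the S aldehyde for the mirror-image half.

Step 12
Reactants: 21 (2S)-6-[(tert-butyldimethylsilyl)oxy]-5-oxo-2-(propan-2-yl)hexanal; 14 tert-butyl (2E)-2-({[2-(diethoxyphosphoryl)acetyl]oxy}methyl)-3-(4,4,5,5-tetramethyl-1,3,2-dioxaborolan-2-yl)prop-2-enoate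
Product: 22 tert-butyl (2E)-2-[({(2E,4S)-8-[(tert-butyldimethylsilyl)oxy]-7-oxo-4-(propan-2-yl)oct-2-enoyl}oxy)methyl]-3-(4,4,5,5-tetramethyl-1,3,2-dioxaborolan-2-yl)prop-2-enoate
Conditions: LiCl, i-Pr2NEt, MeCN, 0 °C → rt
Reagents that add atoms: none
Why: aldehyde-selective, E-selective Horner–Wadsworth–Emmons olefination under Masamune–Roush conditions, run as in step 8 on the antipodal aldehyde.

Step 13
Reactants: 22 tert-butyl (2E)-2-[({(2E,4S)-8-[(tert-butyldimethylsilyl)oxy]-7-oxo-4-(propan-2-yl)oct-2-enoyl}oxy)methyl]-3-(4,4,5,5-tetramethyl-1,3,2-dioxaborolan-2-yl)prop-2-enoate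
Product: 25 tert-butyl (5aR,6S,9R,9aR)-9-{[(tert-butyldimethylsilyl)oxy]methyl}-9-hydroxy-1-oxo-6-(propan-2-yl)-1,3,5a,6,7,8,9,9a-octahydro-2-benzoxepine-4-carboxylate, via alkenylrhodium species 23 (not isolated), via lactone rhodium enolate 24 (not isolated)
Conditions: [Rh(OH)((R)-BINAP)]2 (2.5 mol %), Et3N (1 equiv), 1,4-dioxane/H2O (20:1), 0.01 M, 60 °C
Reagents that add atoms: none
Why: Proposed new method: the mirror-image run of step 9, in which insertion of the alkenylrhodium into the tethered enoate (closest known type: Rh-catalysed conjugate addition–aldol cyclization of enone–ketones) is followed by the Zimmerman–Traxler aldol of the lactone-locked E-enolate, the (R)-ligand now selecting the opposite enoate face so that C5a, C9a and C9 should come out as in 25.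

Step 14
Reactants: 25 tert-butyl (5aR,6S,9R,9aR)-9-{[(tert-butyldimethylsilyl)oxy]methyl}-9-hydroxy-1-oxo-6-(propan-2-yl)-1,3,5a,6,7,8,9,9a-octahydro-2-benzoxepine-4-carboxylate
Product: 26 tert-butyl (5aR,6S,9R,9aR)-9-hydroxy-9-(hydroxymethyl)-1-oxo-6-(propan-2-yl)-1,3,5a,6,7,8,9,9a-octahydro-2-benzoxepine-4-carboxylate
Conditions: HF·pyridine, pyridine, THF, 0 °C → rt
Reagents that add atoms: none
Why: fluoride-assisted cleavage of the primary silyl ether under buffered conditions that should leave the tert-butyl ester and the lactone intact.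

Step 15
Reactants: 20 (5aS,6R,9S,9aS)-9-{[(tert-butyldimethylsilyl)oxy]methyl}-9-hydroxy-1-oxo-6-(propan-2-yl)-1,3,5a,6,7,8,9,9a-octahydro-2-benzoxepine-4-carboxylic acid; 26 tert-butyl (5aR,6S,9R,9aR)-9-hydroxy-9-(hydroxymethyl)-1-oxo-6-(propan-2-yl)-1,3,5a,6,7,8,9,9a-octahydro-2-benzoxepine-4-carboxylate
Product: 28 tert-butyl (5aR,6S,9R,9aR)-9-({[(5aS,6R,9S,9aS)-9-{[(tert-butyldimethylsilyl)oxy]methyl}-9-hydroxy-1-oxo-6-(propan-2-yl)-1,3,5a,6,7,8,9,9a-octahydro-2-benzoxepine-4-carbonyl]oxy}methyl)-9-hydroxy-1-oxo-6-(propan-2-yl)-1,3,5a,6,7,8,9,9a-octahydro-2-benzoxepine-4-carboxylate, via mixed anhydride 27 (not isolated)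
Conditions: 2,4,6-trichlorobenzoyl chloride, Et3N, THF, rt; then 26, DMAP, toluene, rt
Reagents that add atoms: none
Why: Yamaguchi esterification, in which the mixed anhydride of the enoic acid should acylate only the primary hydroxyl of 26 under DMAP catalysis, the tertiary alcohols of both partners being unreactive.

Step 16
Reactants: 28 tert-butyl (5aR,6S,9R,9aR)-9-({[(5aS,6R,9S,9aS)-9-{[(tert-butyldimethylsilyl)oxy]methyl}-9-hydroxy-1-oxo-6-(propan-2-yl)-1,3,5a,6,7,8,9,9a-octahydro-2-benzoxepine-4-carbonyl]oxy}methyl)-9-hydroxy-1-oxo-6-(propan-2-yl)-1,3,5a,6,7,8,9,9a-octahydro-2-benzoxepine-4-carboxylate (the protected dimer of step 15)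
Product: 29 (5aR,6S,9R,9aR)-9-hydroxy-9-({[(5aS,6R,9S,9aS)-9-hydroxy-9-(hydroxymethyl)-1-oxo-6-(propan-2-yl)-1,3,5a,6,7,8,9,9a-octahydro-2-benzoxepine-4-carbonyl]oxy}methyl)-1-oxo-6-(propan-2-yl)-1,3,5a,6,7,8,9,9a-octahydro-2-benzoxepine-4-carboxylic acid (CNP0340505.1)
Conditions: TFA/CH2Cl2/H2O (10:10:1), 0 °C → rt
Reagents that add atoms: none
Why: global acidolysis in which the tert-butyl ester loses isobutene and the primary TBS ether is solvolysed, while both lactones, the linking ester and the tertiary alcohols should tolerate cold aqueous TFA.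

**Compound list**

1 | 2-[(tert-butyldimethylsilyl)oxy]acetaldehyde | O=CCO[Si](C)(C)C(C)(C)C | starting material
2 | vinylmagnesium bromide | C=C[Mg]Br | starting material
3 | bromomagnesium 1-[(tert-butyldimethylsilyl)oxy]but-3-en-2-olate (not isolated) | C=CC(O[Mg]Br)CO[Si](C)(C)C(C)(C)C | intermediate
4 | (±)-1-[(tert-butyldimethylsilyl)oxy]but-3-en-2-ol | C=CC(O)CO[Si](C)(C)C(C)(C)C | intermediate
5 | 1-[(tert-butyldimethylsilyl)oxy]but-3-en-2-one | C=CC(=O)CO[Si](C)(C)C(C)(C)C | intermediate
6 | 3-methylbutanal | CC(C)CC=O | starting material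
7 | (2R)-6-[(tert-butyldimethylsilyl)oxy]-5-oxo-2-(propan-2-yl)hexanal | CC(C)[C@H](C=O)CCC(=O)CO[Si](C)(C)C(C)(C)C | intermediate
8 | tert-butyl 2-(bromomethyl)prop-2-enoate | C=C(CBr)C(=O)OC(C)(C)C | starting material
9 | tert-butyl 2,3-dibromo-2-(bromomethyl)propanoate | BrCC(Br)(CBr)C(=O)OC(C)(C)C | intermediate
10 | tert-butyl (2Z)-3-bromo-2-(bromomethyl)prop-2-enoate | Br/C=C(\CBr)C(=O)OC(C)(C)C | intermediate
11 | 2-(diethoxyphosphoryl)acetic acid | CCOP(=O)(CC(=O)O)OCC | starting material
12 | potassium 2-(diethoxyphosphoryl)acetate (not isolated) | CCOP(=O)(CC(=O)[O-])OCC.[K+] | intermediate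
13 | tert-butyl (2E)-3-bromo-2-({[2-(diethoxyphosphoryl)acetyl]oxy}methyl)prop-2-enoate | CCOP(=O)(OCC)CC(=O)OC/C(=C\Br)C(=O)OC(C)(C)C | intermediate
14 | tert-butyl (2E)-2-({[2-(diethoxyphosphoryl)acetyl]oxy}methyl)-3-(4,4,5,5-tetramethyl-1,3,2-dioxaborolan-2-yl)prop-2-enoate | CCOP(=O)(OCC)CC(=O)OC/C(=C\B1OC(C)(C)C(C)(C)O1)C(=O)OC(C)(C)C | intermediate
15 | lithium salt of the phosphonate carbanion of 14 (not isolated) | CCOP(=O)(OCC)[CH-]C(=O)OC/C(=C\B1OC(C)(C)C(C)(C)O1)C(=O)OC(C)(C)C.[Li+] | intermediate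
16 | tert-butyl (2E)-2-[({(2E,4R)-8-[(tert-butyldimethylsilyl)oxy]-7-oxo-4-(propan-2-yl)oct-2-enoyl}oxy)methyl]-3-(4,4,5,5-tetramethyl-1,3,2-dioxaborolan-2-yl)prop-2-enoate | CC(C)[C@H](/C=C/C(=O)OC/C(=C\B1OC(C)(C)C(C)(C)O1)C(=O)OC(C)(C)C)CCC(=O)CO[Si](C)(C)C(C)(C)C | intermediate
17 | alkenylrhodium(I) species from 16 (not isolated) | CC(C)[C@H](/C=C/C(=O)OC/C(=C\[Rh])C(=O)OC(C)(C)C)CCC(=O)CO[Si](C)(C)C(C)(C)C | intermediate
18 | rhodium enolate of the (5aS)-lactone with the (R)-keto side chain (not isolated) | CC(C)[C@@H](CCC(=O)CO[Si](C)(C)C(C)(C)C)[C@H]1C=C(C(=O)OC(C)(C)C)COC(O[Rh])=C1 | intermediate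
19 | tert-butyl (5aS,6R,9S,9aS)-9-{[(tert-butyldimethylsilyl)oxy]methyl}-9-hydroxy-1-oxo-6-(propan-2-yl)-1,3,5a,6,7,8,9,9a-octahydro-2-benzoxepine-4-carboxylate | CC(C)[C@H]1CC[C@@](O)(CO[Si](C)(C)C(C)(C)C)[C@H]2C(=O)OCC(C(=O)OC(C)(C)C)=C[C@H]12 | intermediate
20 | (5aS,6R,9S,9aS)-9-{[(tert-butyldimethylsilyl)oxy]methyl}-9-hydroxy-1-oxo-6-(propan-2-yl)-1,3,5a,6,7,8,9,9a-octahydro-2-benzoxepine-4-carboxylic acid | CC(C)[C@H]1CC[C@@](O)(CO[Si](C)(C)C(C)(C)C)[C@H]2C(=O)OCC(C(=O)O)=C[C@H]12 | intermediate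
21 | (2S)-6-[(tert-butyldimethylsilyl)oxy]-5-oxo-2-(propan-2-yl)hexanal | CC(C)[C@@H](C=O)CCC(=O)CO[Si](C)(C)C(C)(C)C | intermediate
22 | tert-butyl (2E)-2-[({(2E,4S)-8-[(tert-butyldimethylsilyl)oxy]-7-oxo-4-(propan-2-yl)oct-2-enoyl}oxy)methyl]-3-(4,4,5,5-tetramethyl-1,3,2-dioxaborolan-2-yl)prop-2-enoate | CC(C)[C@@H](/C=C/C(=O)OC/C(=C\B1OC(C)(C)C(C)(C)O1)C(=O)OC(C)(C)C)CCC(=O)CO[Si](C)(C)C(C)(C)C | intermediate
23 | alkenylrhodium(I) species from 22 (not isolated) | CC(C)[C@@H](/C=C/C(=O)OC/C(=C\[Rh])C(=O)OC(C)(C)C)CCC(=O)CO[Si](C)(C)C(C)(C)C | intermediate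
24 | rhodium enolate of the (5aR)-lactone with the (S)-keto side chain (not isolated) | CC(C)[C@H](CCC(=O)CO[Si](C)(C)C(C)(C)C)[C@@H]1C=C(C(=O)OC(C)(C)C)COC(O[Rh])=C1 | intermediate
25 | tert-butyl (5aR,6S,9R,9aR)-9-{[(tert-butyldimethylsilyl)oxy]methyl}-9-hydroxy-1-oxo-6-(propan-2-yl)-1,3,5a,6,7,8,9,9a-octahydro-2-benzoxepine-4-carboxylate | CC(C)[C@@H]1CC[C@](O)(CO[Si](C)(C)C(C)(C)C)[C@@H]2C(=O)OCC(C(=O)OC(C)(C)C)=C[C@@H]12 | intermediate
26 | tert-butyl (5aR,6S,9R,9aR)-9-hydroxy-9-(hydroxymethyl)-1-oxo-6-(propan-2-yl)-1,3,5a,6,7,8,9,9a-octahydro-2-benzoxepine-4-carboxylate | CC(C)[C@@H]1CC[C@](O)(CO)[C@@H]2C(=O)OCC(C(=O)OC(C)(C)C)=C[C@@H]12 | intermediate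
27 | mixed anhydride of 20 with 2,4,6-trichlorobenzoic acid (not isolated) | CC(C)[C@H]1CC[C@@](O)(CO[Si](C)(C)C(C)(C)C)[C@H]2C(=O)OCC(C(=O)OC(=O)c3c(Cl)cc(Cl)cc3Cl)=C[C@H]12 | intermediate
28 | tert-butyl (5aR,6S,9R,9aR)-9-({[(5aS,6R,9S,9aS)-9-{[(tert-butyldimethylsilyl)oxy]methyl}-9-hydroxy-1-oxo-6-(propan-2-yl)-1,3,5a,6,7,8,9,9a-octahydro-2-benzoxepine-4-carbonyl]oxy}methyl)-9-hydroxy-1-oxo-6-(propan-2-yl)-1,3,5a,6,7,8,9,9a-octahydro-2-benzoxepine-4-carboxylate | CC(C)[C@H]1CC[C@@](O)(CO[Si](C)(C)C(C)(C)C)[C@H]2C(=O)OCC(C(=O)OC[C@@]3(O)CC[C@@H](C(C)C)[C@@H]4C=C(C(=O)OC(C)(C)C)COC(=O)[C@H]43)=C[C@H]12 | intermediate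
29 | CNP0340505.1, (5aR,6S,9R,9aR)-9-hydroxy-9-({[(5aS,6R,9S,9aS)-9-hydroxy-9-(hydroxymethyl)-1-oxo-6-(propan-2-yl)-1,3,5a,6,7,8,9,9a-octahydro-2-benzoxepine-4-carbonyl]oxy}methyl)-1-oxo-6-(propan-2-yl)-1,3,5a,6,7,8,9,9a-octahydro-2-benzoxepine-4-carboxylic acid | CC(C)[C@H]1CC[C@@](O)(CO)[C@H]2C(=O)OCC(C(=O)OC[C@@]3(O)CC[C@@H](C(C)C)[C@@H]4C=C(C(=O)O)COC(=O)[C@H]43)=C[C@H]12 | target

**Count**

Total steps: 16. Longest linear sequence: 9 (steps 4, 5, 6, 7, 8, 9, 10, 15, 16).

**Steps most likely to fail**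

1. Step 9 (Proposed new method). The ring closure needs the ester tether in its disfavoured s-cis rotamer, so hydrolysis of the alkenylrhodium (protodeboronation), intermolecular addition, or protonation of the enolate before the aldol may outrun the cascade. Fallback with known chemistry, setting out from 7 and 13 and coming back at 19: Horner–Wadsworth–Emmons reaction of 7 with the bromo phosphonate 13 (LiBr, Et3N, THF) should give the alkenyl bromide tert-butyl (2E)-3-bromo-2-[({(2E,4R)-8-[(tert-butyldimethylsilyl)oxy]-7-oxo-4-(propan-2-yl)oct-2-enoyl}oxy)methyl]prop-2-enoate F1. F1 is then cyclized under the nickel(0)/dialkylzinc conditions established for the three-component conjugate addition–aldol coupling of organic halides, acrylates and carbonyl compounds (Ni(cod)2 cat., Et2Zn, THF, 0 °C, high dilution). Oxidative addition replaces transmetalation, no water is present, and the enolate is passed on as a zinc enolate that can only undergo the aldol. The lactone-locked E-enolate should give the same relative configuration at C9a and C9; C5a would then rest on the resident C6 centre or an added chiral phosphine, so 19 may have to be separated from its C5a epimer.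

2. Step 13 (Proposed new method). The same kinetic competition applies in the mirror-image series, and face selection at C5a may erode if ligand and C6 centre are mismatched. Fallback with known chemistry, setting out from 21 and 13 and coming back at 25: olefination of 21 with 13 (LiBr, Et3N, THF) should give tert-butyl (2E)-3-bromo-2-[({(2E,4S)-8-[(tert-butyldimethylsilyl)oxy]-7-oxo-4-(propan-2-yl)oct-2-enoyl}oxy)methyl]prop-2-enoate F2, which is closed to 25 by the same nickel(0)/diethylzinc conjugate addition–aldol coupling in a water-free medium.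

3. Step 15. The free primary hydroxyl of 26 may attack its own lactone carbonyl under Et3N/DMAP (translactonization to a five-membered lactone), and acylation of this neopentyl-type hydroxyl is slow. Fallback, setting out from 22 and 20 and coming back at 28: the silyl ether of 22 is cleaved (AcOH/THF/H2O, rt) to the hydroxy ketone tert-butyl (2E)-2-[({(2E,4S)-8-hydroxy-7-oxo-4-(propan-2-yl)oct-2-enoyl}oxy)methyl]-3-(4,4,5,5-tetramethyl-1,3,2-dioxaborolan-2-yl)prop-2-enoate F3. Its unhindered primary hydroxyl, which has no lactone to attack, is esterified with 20 under Yamaguchi conditions to give the open-chain ester of 20 with F3, F4. The cascade of step 13 ([Rh(OH)((R)-BINAP)]2, Et3N, dioxane/H2O, 60 °C) is then run on F4, so the second bicycle is built with the linking ester already in place, giving 28 directly.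

**Further compounds**

F1 | step 9 | tert-butyl (2E)-3-bromo-2-[({(2E,4R)-8-[(tert-butyldimethylsilyl)oxy]-7-oxo-4-(propan-2-yl)oct-2-enoyl}oxy)methyl]prop-2-enoate | CC(C)[C@H](/C=C/C(=O)OC/C(=C\Br)C(=O)OC(C)(C)C)CCC(=O)CO[Si](C)(C)C(C)(C)C
F2 | step 13 | tert-butyl (2E)-3-bromo-2-[({(2E,4S)-8-[(tert-butyldimethylsilyl)oxy]-7-oxo-4-(propan-2-yl)oct-2-enoyl}oxy)methyl]prop-2-enoate | CC(C)[C@@H](/C=C/C(=O)OC/C(=C\Br)C(=O)OC(C)(C)C)CCC(=O)CO[Si](C)(C)C(C)(C)C
F3 | step 15 | tert-butyl (2E)-2-[({(2E,4S)-8-hydroxy-7-oxo-4-(propan-2-yl)oct-2-enoyl}oxy)methyl]-3-(4,4,5,5-tetramethyl-1,3,2-dioxaborolan-2-yl)prop-2-enoate | CC(C)[C@@H](/C=C/C(=O)OC/C(=C\B1OC(C)(C)C(C)(C)O1)C(=O)OC(C)(C)C)CCC(=O)CO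
F4 | step 15 | ester of acid 20 with the primary hydroxyl of F3 | CC(C)[C@H]1CC[C@@](O)(CO[Si](C)(C)C(C)(C)C)[C@H]2C(=O)OCC(C(=O)OCC(=O)CC[C@@H](C(C)C)/C=C/C(=O)OC/C(=C\B3OC(C)(C)C(C)(C)O3)C(=O)OC(C)(C)C)=C[C@H]12
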